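With the chain numbered C1 (alkyne CH) to C15 (ethyl CH3), the plan rests on cutting C12–C13 of the oxolane ring (O, C10, C11, C12, C13). C12 carries bromine, so it can pass through a ketone next to C13, and C13 sits on the ring oxygen. An acyl radical at C12 can therefore close onto an enol-ether carbon tethered through O–C10. One operation forms the ring, sets C13 cis to C10 and leaves the C12 carbonyl for later inversion to bromide. The precursor is Se-phenyl selenoester 13, a syn-C9,C10 bis(benzyloxy) pentanoate whose C10 oxygen bears an (E)-β-methoxycarbonylvinyl group.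

Key step: step 9

Assumption: 3,4-O-isopropylidene-D-mannitol 1 (the mono-acetonide of D-mannitol) and 4-methoxybenzyl propargyl ether 23 are taken as catalogue compounds; the usual Sharpless facial rule is taken to hold for the Z-allylic alcohol, so L-(+)-diethyl tartrate should give the (6S,7R)-oxirane.

Step 1
Reactants: 1 3,4-O-isopropylidene-D-mannitol
Product: 2 1,2,5,6-tetra-O-benzyl-3,4-O-isopropylidene-D-mannitol
Conditions: NaH, BnBr, Bu4NI (cat.), DMF, 0 °C to rt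
Reagents that add atoms: benzyl bromide BrCc1ccccc1
Why: Williamson etherification of the four free hydroxyls; no stereocentre is touched.

Step 2
Reactants: 2 1,2,5,6-tetra-O-benzyl-3,4-O-isopropylidene-D-mannitol
Product: 3 1,2,5,6-tetra-O-benzyl-D-mannitol
Conditions: AcOH/H2O (4:1), 80 °C
Reagents that add atoms: none
Why: Acid-catalysed acetal hydrolysis frees the C3,C4 diol while benzyl ethers are stable.

Step 3
Reactants: 3 1,2,5,6-tetra-O-benzyl-D-mannitol
Product: 4 (R)-2,3-bis(benzyloxy)propanal (two equivalents per mole of 3)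
Conditions: NaIO4 on SiO2, CH2Cl2, rt; used at once
Reagents that add atoms: none
Why: Periodate glycol cleavage of the central diol of the C2-symmetric tetraether gives two identical α-alkoxy aldehydes under neutral, non-aqueous conditions that should not epimerise C9.

Step 4
Reactants: 5 tert-butyl acetate
Product: 7 tert-butyl[(1-tert-butoxyethenyl)oxy]dimethylsilane, via lithium enolate 6 (not isolated)
Conditions: LDA, THF, −78 °C; TBSCl, DMPU, −78 °C to rt
Reagents that add atoms: tert-butyldimethylsilyl chloride CC(C)(C)[Si](C)(C)Cl; lithium diisopropylamide [Li]N(C(C)C)C(C)C (lithium only in 6)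
Why: O-silylation of the ester enolate in the presence of DMPU gives the ketene silyl acetal.

Step 5
Reactants: 4 (R)-2,3-bis(benzyloxy)propanal; 7 tert-butyl[(1-tert-butoxyethenyl)oxy]dimethylsilane
Product: 8 tert-butyl (3R,4R)-4,5-bis(benzyloxy)-3-hydroxypentanoate
Conditions: MgBr2·OEt2, CH2Cl2, −78 to −20 °C; aq. HCl work-up
Reagents that add atoms: none
Why: Mukaiyama aldol under Cram-chelate control: MgBr2 ties the aldehyde and α-benzyloxy oxygens into a five-membered chelate and the ketene acetal attacks anti to CH2OBn, which sets C10 as R (C9,C10-syn).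

Step 6
Reactants: 8 tert-butyl (3R,4R)-4,5-bis(benzyloxy)-3-hydroxypentanoate; 9 methyl propiolate
Product: 10 tert-butyl (3R,4R)-4,5-bis(benzyloxy)-3-{[(1E)-3-methoxy-3-oxoprop-1-en-1-yl]oxy}pentanoate
Conditions: N-methylmorpholine, CH2Cl2, rt
Reagents that add atoms: none
Why: Amine-catalysed oxa-Michael addition of the secondary alcohol to the ynoate gives the (E)-β-alkoxyacrylate.

Step 7
Reactants: 10 tert-butyl (3R,4R)-4,5-bis(benzyloxy)-3-{[(1E)-3-methoxy-3-oxoprop-1-en-1-yl]oxy}pentanoate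
Product: 11 (3R,4R)-4,5-bis(benzyloxy)-3-{[(1E)-3-methoxy-3-oxoprop-1-en-1-yl]oxy}pentanoic acid
Conditions: TFA/CH2Cl2 (1:4), 0 °C to rt
Reagents that add atoms: none
Why: Acidolysis of the tert-butyl ester through the tert-butyl cation leaves the methyl ester, the vinylogous carbonate and the benzyl ethers intact.

Step 8
Reactants: 11 (3R,4R)-4,5-bis(benzyloxy)-3-{[(1E)-3-methoxy-3-oxoprop-1-en-1-yl]oxy}pentanoic acid; 12 diphenyl diselenide
Product: 13 Se-phenyl (3R,4R)-4,5-bis(benzyloxy)-3-{[(1E)-3-methoxy-3-oxoprop-1-en-1-yl]oxy}pentaneselenoate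
Conditions: PBu3, CH2Cl2, 0 °C to rt
Reagents that add atoms: none
Why: Phosphine/diselenide activation converts the acid into an acyloxyphosphonium ion that benzeneselenolate captures to give the selenoester.

Step 9
Reactants: 13 Se-phenyl (3R,4R)-4,5-bis(benzyloxy)-3-{[(1E)-3-methoxy-3-oxoprop-1-en-1-yl]oxy}pentaneselenoate
Product: 14 methyl 2-{(2R,5R)-5-[(1R)-1,2-bis(benzyloxy)ethyl]-3-oxooxolan-2-yl}acetate
Conditions: (Me3Si)3SiH, Et3B, air, PhMe (dilute), 0 °C to rt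
Reagents that add atoms: none
Why: Et3B and oxygen start a chain in which the silyl radical abstracts PhSe from 13, the nucleophilic C12 acyl radical adds to the electron-poor β-carbon C13 of the vinylogous carbonate, and the α-ester radical at C14 takes hydrogen from the silane. The closest known reaction type is the acyl radical cyclisation of acyl selenides onto β-alkoxyacrylates, which gives cis-2,5-disubstituted oxolan-3-ones. The oxolane ring (O, C10, C11, C12, C13) closes in the 5-exo-trig mode. The new stereocentre C13 is controlled by C10 through a chair-like transition state in which the C10 side chain and the acrylate are both pseudo-equatorial, which leads to the 2,5-cis ring (2R,5R). The step needs cis selectivity and ring closure that outruns loss of CO or direct reduction of the acyl radical; the activated (E)-acrylate acceptor, the primary acyl radical, the low temperature and the low silane concentration should secure both.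

Step 10
Reactants: 14 methyl 2-{(2R,5R)-5-[(1R)-1,2-bis(benzyloxy)ethyl]-3-oxooxolan-2-yl}acetate
Product: 15 methyl 2-{(2R,3R,5R)-5-[(1R)-1,2-bis(benzyloxy)ethyl]-3-hydroxyoxolan-2-yl}acetate
Conditions: LiB(s-Bu)3H (L-Selectride), THF, −78 °C; NH4Cl quench at −78 °C
Reagents that add atoms: none
Why: Substrate-controlled reduction: the bulky hydride attacks the C12 ketone from the face opposite the two cis ring substituents, so the hydroxyl ends up cis to both (12R).

Step 11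
Reactants: 15 methyl 2-{(2R,3R,5R)-5-[(1R)-1,2-bis(benzyloxy)ethyl]-3-hydroxyoxolan-2-yl}acetate
Product: 16 methyl 2-{(2R,3R,5R)-5-[(1R)-1,2-bis(benzyloxy)ethyl]-3-[(tert-butyldimethylsilyl)oxy]oxolan-2-yl}acetate
Conditions: TBSOTf, 2,6-lutidine, CH2Cl2, −78 to 0 °C
Reagents that add atoms: tert-butyldimethylsilyl triflate CC(C)(C)[Si](C)(C)OS(=O)(=O)C(F)(F)F
Why: Silylation with the silyl triflate blocks the C12 hydroxyl, which would otherwise lactonise onto the cis ester arm or later close a second ether ring.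

Step 12
Reactants: 16 methyl 2-{(2R,3R,5R)-5-[(1R)-1,2-bis(benzyloxy)ethyl]-3-[(tert-butyldimethylsilyl)oxy]oxolan-2-yl}acetate
Product: 17 2-{(2R,3R,5R)-5-[(1R)-1,2-bis(benzyloxy)ethyl]-3-[(tert-butyldimethylsilyl)oxy]oxolan-2-yl}ethan-1-ol
Conditions: i-Bu2AlH, CH2Cl2, −78 to 0 °C; Rochelle salt work-up
Reagents that add atoms: none
Why: Hydride reduction of the ester to the primary alcohol; silyl and benzyl ethers are inert.

Step 13
Reactants: 17 2-{(2R,3R,5R)-5-[(1R)-1,2-bis(benzyloxy)ethyl]-3-[(tert-butyldimethylsilyl)oxy]oxolan-2-yl}ethan-1-ol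
Product: 19 tert-butyl({(2R,3R,5R)-5-[(1R)-1,2-bis(benzyloxy)ethyl]-2-ethyloxolan-3-yl}oxy)dimethylsilane, via primary tosylate 18 (not isolated)
Conditions: TsCl, Et3N, DMAP (cat.), CH2Cl2, rt; crude tosylate then LiEt3BH, THF, 0 °C to rt
Reagents that add atoms: p-toluenesulfonyl chloride Cc1ccc(cc1)S(Cl)(=O)=O (tosyl group only in 18)
Why: Sulfonylation followed by SN2 hydride displacement of the unhindered primary tosylate turns C15 into the methyl of the ethyl group.

Step 14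
Reactants: 19 tert-butyl({(2R,3R,5R)-5-[(1R)-1,2-bis(benzyloxy)ethyl]-2-ethyloxolan-3-yl}oxy)dimethylsilane
Product: 20 (1R)-1-{(2R,4R,5R)-4-[(tert-butyldimethylsilyl)oxy]-5-ethyloxolan-2-yl}ethane-1,2-diol
Conditions: H2 (1 atm), 10% Pd/C, EtOAc, rt
Reagents that add atoms: none
Why: Hydrogenolysis removes both benzyl ethers while no unsaturation is yet present and the silyl ether survives in a neutral solvent.

Step 15
Reactants: 20 (1R)-1-{(2R,4R,5R)-4-[(tert-butyldimethylsilyl)oxy]-5-ethyloxolan-2-yl}ethane-1,2-diol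
Product: 22 tert-butyl({(2R,3R,5R)-2-ethyl-5-[(2R)-oxiran-2-yl]oxolan-3-yl}oxy)dimethylsilane, via primary tosylate 21 (not isolated)
Conditions: NaH, 1-(p-toluenesulfonyl)imidazole, THF, 0 °C to rt
Reagents that add atoms: 1-(p-toluenesulfonyl)imidazole Cc1ccc(cc1)S(=O)(=O)n1ccnc1 (tosyl group only in 21)
Why: Selective sulfonylation of the primary alkoxide and intramolecular Williamson closure by the C9 alkoxide give the terminal oxirane; the C9–O bond is never broken, so C9 stays R.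

Step 16
Reactants: 22 tert-butyl({(2R,3R,5R)-2-ethyl-5-[(2R)-oxiran-2-yl]oxolan-3-yl}oxy)dimethylsilane; 23 1-methoxy-4-[(prop-2-yn-1-yloxy)methyl]benzene
Product: 25 (1R)-1-{(2R,4R,5R)-4-[(tert-butyldimethylsilyl)oxy]-5-ethyloxolan-2-yl}-5-[(4-methoxybenzyl)oxy]pent-3-yn-1-ol, via lithium acetylide 24 (not isolated)
Conditions: 23, n-BuLi, THF, −78 °C; BF3·OEt2; then 22, −78 °C
Reagents that add atoms: n-butyllithium [Li]CCCC (lithium only in 24)
Why: Yamaguchi–Hirao alkynylation: the BF3-activated oxirane is opened at the unhindered C8 by the acetylide, forming C7–C8 and leaving the (9R)-alcohol.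

Step 17
Reactants: 25 (1R)-1-{(2R,4R,5R)-4-[(tert-butyldimethylsilyl)oxy]-5-ethyloxolan-2-yl}-5-[(4-methoxybenzyl)oxy]pent-3-yn-1-ol
Product: 26 (2R,3R,5R)-2-ethyl-5-{(1R)-1-hydroxy-5-[(4-methoxybenzyl)oxy]pent-3-yn-1-yl}oxolan-3-ol
Conditions: Bu4NF, THF, rt to 40 °C
Reagents that add atoms: none
Why: Fluoride cleaves the Si–O bond of the silyl ether; the PMB ether is untouched.

Step 18
Reactants: 26 (2R,3R,5R)-2-ethyl-5-{(1R)-1-hydroxy-5-[(4-methoxybenzyl)oxy]pent-3-yn-1-yl}oxolan-3-ol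
Product: 27 (2R,3S,5R)-3-bromo-5-{(1S)-1-bromo-5-[(4-methoxybenzyl)oxy]pent-3-yn-1-yl}-2-ethyloxolane
Conditions: CBr4, (n-C8H17)3P, 2,6-di-tert-butylpyridine, PhMe, 70 °C
Reagents that add atoms: carbon tetrabromide BrC(Br)(Br)Br
Why: Double Appel reaction: bromide displaces each alkoxyphosphonium group by SN2 with inversion, giving 9S and 12S, the latter trans to the ethyl group.

Step 19
Reactants: 27 (2R,3S,5R)-3-bromo-5-{(1S)-1-bromo-5-[(4-methoxybenzyl)oxy]pent-3-yn-1-yl}-2-ethyloxolane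
Product: 28 (5S)-5-bromo-5-[(2R,4S,5R)-4-bromo-5-ethyloxolan-2-yl]pent-2-yn-1-ol
Conditions: DDQ, CH2Cl2/pH 7 buffer, 0 °C to rt
Reagents that add atoms: none
Why: Oxidative cleavage of the electron-rich PMB ether by DDQ and hydrolysis of the oxocarbenium ion free the propargylic alcohol without touching the bromides.

Step 20
Reactants: 28 (5S)-5-bromo-5-[(2R,4S,5R)-4-bromo-5-ethyloxolan-2-yl]pent-2-yn-1-ol
Product: 29 (2Z,5S)-5-bromo-5-[(2R,4S,5R)-4-bromo-5-ethyloxolan-2-yl]pent-2-en-1-ol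
Conditions: H2 (1 atm), Pd/CaCO3 poisoned with Pb(OAc)2 (Lindlar catalyst), quinoline, EtOAc, rt
Reagents that add atoms: none
Why: Lindlar semi-hydrogenation adds hydrogen syn to the alkyne and stops at the Z-alkene; alkyl bromides are inert.

Step 21
Reactants: 29 (2Z,5S)-5-bromo-5-[(2R,4S,5R)-4-bromo-5-ethyloxolan-2-yl]pent-2-en-1-ol
Product: 30 {(2S,3R)-3-[(2S)-2-bromo-2-((2R,4S,5R)-4-bromo-5-ethyloxolan-2-yl)ethyl]oxiran-2-yl}methanol
Conditions: Ti(OiPr)4, L-(+)-diethyl tartrate (stoichiometric), t-BuOOH, 4 Å MS, CH2Cl2, −20 °C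
Reagents that add atoms: tert-butyl hydroperoxide CC(C)(C)OO
Why: Katsuki–Sharpless asymmetric epoxidation: the titanium–L-tartrate complex delivers oxygen to the face that makes the carbinol-bearing carbon C6 S, and syn addition to the Z-alkene gives the cis-oxirane with C7 R, under reagent control.

Step 22
Reactants: 31 3-(trimethylsilyl)prop-2-ynal
Product: 32 [(3E)-4-iodobut-3-en-1-yn-1-yl]trimethylsilane
Conditions: CrCl2, CHI3, THF, 0 °C to rt; minor Z isomer removed by chromatography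
Reagents that add atoms: iodoform IC(I)I
Why: Takai iodo-olefination: the geminal dichromium species adds to the aldehyde and eliminates to the (E)-vinyl iodide.

Step 23
Reactants: 30 {(2S,3R)-3-[(2S)-2-bromo-2-((2R,4S,5R)-4-bromo-5-ethyloxolan-2-yl)ethyl]oxiran-2-yl}methanol; 32 [(3E)-4-iodobut-3-en-1-yn-1-yl]trimethylsilane
Product: 36 trimethyl[(3E)-5-{(2S,3R)-3-[(2S)-2-bromo-2-((2R,4S,5R)-4-bromo-5-ethyloxolan-2-yl)ethyl]oxiran-2-yl}pent-3-en-1-yn-1-yl]silane, via epoxy triflate 33 (not isolated), via alkenyllithium 34 (not isolated), via lithium dialkenylcuprate 35 (not isolated)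
Conditions: 32, t-BuLi (2 equiv), Et2O, −78 °C; CuI (0.5 equiv), −40 °C; separately 30, Tf2O, 2,6-lutidine, CH2Cl2, −78 °C; triflate added to the cuprate, Et2O, −78 to −40 °C; NH4Cl work-up
Reagents that add atoms: triflic anhydride O=S(=O)(OS(=O)(=O)C(F)(F)F)C(F)(F)F (triflyl group only in 33); tert-butyllithium [Li]C(C)(C)C (lithium only in 34 and 35); CuI [Cu]I (copper only in 35)
Why: Iodine–lithium exchange and Gilman cuprate formation keep the E geometry, and SN2 displacement of the primary triflate by the alkenyl cuprate forms C4–C5 faster than the oxirane or the secondary bromides can react at low temperature.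

Step 24
Reactants: 36 trimethyl[(3E)-5-{(2S,3R)-3-[(2S)-2-bromo-2-((2R,4S,5R)-4-bromo-5-ethyloxolan-2-yl)ethyl]oxiran-2-yl}pent-3-en-1-yn-1-yl]silane
Product: 37 (3E,6S,7R,9S,10R,12S,13R)-9,12-dibromo-6,7:10,13-diepoxypentadec-3-en-1-yne
Conditions: K2CO3, MeOH, 0 °C to rt
Reagents that add atoms: none
Why: Methoxide-mediated protodesilylation of the alkynylsilane is mild enough to leave the oxirane and both secondary bromides in place.

Compound list
1 | 3,4-O-isopropylidene-D-mannitol | OC[C@@H](O)[C@H]1OC(C)(C)O[C@@H]1[C@H](O)CO | starting material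
2 | 1,2,5,6-tetra-O-benzyl-3,4-O-isopropylidene-D-mannitol | c1ccccc1COC[C@@H](OCc1ccccc1)[C@H]1OC(C)(C)O[C@@H]1[C@H](OCc1ccccc1)COCc1ccccc1 | intermediate
3 | 1,2,5,6-tetra-O-benzyl-D-mannitol | c1ccccc1COC[C@@H](OCc1ccccc1)[C@@H](O)[C@H](O)[C@H](OCc1ccccc1)COCc1ccccc1 | intermediate
4 | (R)-2,3-bis(benzyloxy)propanal | O=C[C@H](OCc1ccccc1)COCc1ccccc1 | intermediate
5 | tert-butyl acetate | CC(=O)OC(C)(C)C | starting material
6 | lithium enolate of tert-butyl acetate | [Li+].[O-]C(=C)OC(C)(C)C | intermediate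
7 | tert-butyl[(1-tert-butoxyethenyl)oxy]dimethylsilane | C=C(OC(C)(C)C)O[Si](C)(C)C(C)(C)C | intermediate
8 | tert-butyl (3R,4R)-4,5-bis(benzyloxy)-3-hydroxypentanoate | CC(C)(C)OC(=O)C[C@@H](O)[C@H](OCc1ccccc1)COCc1ccccc1 | intermediate
9 | methyl propiolate | C#CC(=O)OC | starting material
10 | tert-butyl (3R,4R)-4,5-bis(benzyloxy)-3-{[(1E)-3-methoxy-3-oxoprop-1-en-1-yl]oxy}pentanoate | COC(=O)/C=C/O[C@H](CC(=O)OC(C)(C)C)[C@H](OCc1ccccc1)COCc1ccccc1 | intermediate
11 | (3R,4R)-4,5-bis(benzyloxy)-3-{[(1E)-3-methoxy-3-oxoprop-1-en-1-yl]oxy}pentanoic acid | COC(=O)/C=C/O[C@H](CC(=O)O)[C@H](OCc1ccccc1)COCc1ccccc1 | intermediate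
12 | diphenyl diselenide | c1ccccc1[Se][Se]c1ccccc1 | starting material
13 | Se-phenyl (3R,4R)-4,5-bis(benzyloxy)-3-{[(1E)-3-methoxy-3-oxoprop-1-en-1-yl]oxy}pentaneselenoate | COC(=O)/C=C/O[C@H](CC(=O)[Se]c1ccccc1)[C@H](OCc1ccccc1)COCc1ccccc1 | intermediate
14 | methyl 2-{(2R,5R)-5-[(1R)-1,2-bis(benzyloxy)ethyl]-3-oxooxolan-2-yl}acetate | c1ccccc1COC[C@@H](OCc1ccccc1)[C@H]1CC(=O)[C@@H](CC(=O)OC)O1 | intermediate
15 | methyl 2-{(2R,3R,5R)-5-[(1R)-1,2-bis(benzyloxy)ethyl]-3-hydroxyoxolan-2-yl}acetate | c1ccccc1COC[C@@H](OCc1ccccc1)[C@H]1C[C@@H](O)[C@@H](CC(=O)OC)O1 | intermediate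
16 | methyl 2-{(2R,3R,5R)-5-[(1R)-1,2-bis(benzyloxy)ethyl]-3-[(tert-butyldimethylsilyl)oxy]oxolan-2-yl}acetate | c1ccccc1COC[C@@H](OCc1ccccc1)[C@H]1C[C@@H](O[Si](C)(C)C(C)(C)C)[C@@H](CC(=O)OC)O1 | intermediate
17 | 2-{(2R,3R,5R)-5-[(1R)-1,2-bis(benzyloxy)ethyl]-3-[(tert-butyldimethylsilyl)oxy]oxolan-2-yl}ethan-1-ol | c1ccccc1COC[C@@H](OCc1ccccc1)[C@H]1C[C@@H](O[Si](C)(C)C(C)(C)C)[C@@H](CCO)O1 | intermediate
18 | 2-{(2R,3R,5R)-5-[(1R)-1,2-bis(benzyloxy)ethyl]-3-[(tert-butyldimethylsilyl)oxy]oxolan-2-yl}ethyl 4-methylbenzenesulfonate | c1ccccc1COC[C@@H](OCc1ccccc1)[C@H]1C[C@@H](O[Si](C)(C)C(C)(C)C)[C@@H](CCOS(=O)(=O)c2ccc(C)cc2)O1 | intermediate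
19 | tert-butyl({(2R,3R,5R)-5-[(1R)-1,2-bis(benzyloxy)ethyl]-2-ethyloxolan-3-yl}oxy)dimethylsilane | c1ccccc1COC[C@@H](OCc1ccccc1)[C@H]1C[C@@H](O[Si](C)(C)C(C)(C)C)[C@@H](CC)O1 | intermediate
20 | (1R)-1-{(2R,4R,5R)-4-[(tert-butyldimethylsilyl)oxy]-5-ethyloxolan-2-yl}ethane-1,2-diol | OC[C@@H](O)[C@H]1C[C@@H](O[Si](C)(C)C(C)(C)C)[C@@H](CC)O1 | intermediate
21 | (2R)-2-{(2R,4R,5R)-4-[(tert-butyldimethylsilyl)oxy]-5-ethyloxolan-2-yl}-2-hydroxyethyl 4-methylbenzenesulfonate | Cc1ccc(cc1)S(=O)(=O)OC[C@@H](O)[C@H]1C[C@@H](O[Si](C)(C)C(C)(C)C)[C@@H](CC)O1 | intermediate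
22 | tert-butyl({(2R,3R,5R)-2-ethyl-5-[(2R)-oxiran-2-yl]oxolan-3-yl}oxy)dimethylsilane | C1O[C@H]1[C@H]1C[C@@H](O[Si](C)(C)C(C)(C)C)[C@@H](CC)O1 | intermediate
23 | 1-methoxy-4-[(prop-2-yn-1-yloxy)methyl]benzene | C#CCOCc1ccc(OC)cc1 | starting material
24 | lithium acetylide of 23 | [Li]C#CCOCc1ccc(OC)cc1 | intermediate
25 | (1R)-1-{(2R,4R,5R)-4-[(tert-butyldimethylsilyl)oxy]-5-ethyloxolan-2-yl}-5-[(4-methoxybenzyl)oxy]pent-3-yn-1-ol | COc1ccc(cc1)COCC#CC[C@@H](O)[C@H]1C[C@@H](O[Si](C)(C)C(C)(C)C)[C@@H](CC)O1 | intermediate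
26 | (2R,3R,5R)-2-ethyl-5-{(1R)-1-hydroxy-5-[(4-methoxybenzyl)oxy]pent-3-yn-1-yl}oxolan-3-ol | COc1ccc(cc1)COCC#CC[C@@H](O)[C@H]1C[C@@H](O)[C@@H](CC)O1 | intermediate
27 | (2R,3S,5R)-3-bromo-5-{(1S)-1-bromo-5-[(4-methoxybenzyl)oxy]pent-3-yn-1-yl}-2-ethyloxolane | COc1ccc(cc1)COCC#CC[C@H](Br)[C@H]1C[C@H](Br)[C@@H](CC)O1 | intermediate
28 | (5S)-5-bromo-5-[(2R,4S,5R)-4-bromo-5-ethyloxolan-2-yl]pent-2-yn-1-ol | OCC#CC[C@H](Br)[C@H]1C[C@H](Br)[C@@H](CC)O1 | intermediate
29 | (2Z,5S)-5-bromo-5-[(2R,4S,5R)-4-bromo-5-ethyloxolan-2-yl]pent-2-en-1-ol | OC/C=C\C[C@H](Br)[C@H]1C[C@H](Br)[C@@H](CC)O1 | intermediate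
30 | {(2S,3R)-3-[(2S)-2-bromo-2-((2R,4S,5R)-4-bromo-5-ethyloxolan-2-yl)ethyl]oxiran-2-yl}methanol | OC[C@@H]1O[C@@H]1C[C@H](Br)[C@H]1C[C@H](Br)[C@@H](CC)O1 | intermediate
31 | 3-(trimethylsilyl)prop-2-ynal | C[Si](C)(C)C#CC=O | starting material
32 | [(3E)-4-iodobut-3-en-1-yn-1-yl]trimethylsilane | C[Si](C)(C)C#C/C=C/I | intermediate
33 | {(2S,3R)-3-[(2S)-2-bromo-2-((2R,4S,5R)-4-bromo-5-ethyloxolan-2-yl)ethyl]oxiran-2-yl}methyl trifluoromethanesulfonate | FC(F)(F)S(=O)(=O)OC[C@@H]1O[C@@H]1C[C@H](Br)[C@H]1C[C@H](Br)[C@@H](CC)O1 | intermediate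
34 | [(1E)-4-(trimethylsilyl)but-1-en-3-yn-1-yl]lithium | [Li]/C=C/C#C[Si](C)(C)C | intermediate
35 | lithium bis[(1E)-4-(trimethylsilyl)but-1-en-3-yn-1-yl]cuprate | [Li+].C[Si](C)(C)C#C/C=C/[Cu-]/C=C/C#C[Si](C)(C)C | intermediate
36 | trimethyl[(3E)-5-{(2S,3R)-3-[(2S)-2-bromo-2-((2R,4S,5R)-4-bromo-5-ethyloxolan-2-yl)ethyl]oxiran-2-yl}pent-3-en-1-yn-1-yl]silane | C[Si](C)(C)C#C/C=C/C[C@@H]1O[C@@H]1C[C@H](Br)[C@H]1C[C@H](Br)[C@@H](CC)O1 | intermediate
37 | (3E,6S,7R,9S,10R,12S,13R)-9,12-dibromo-6,7:10,13-diepoxypentadec-3-en-1-yne | C#C/C=C/C[C@@H]1O[C@@H]1C[C@H](Br)[C@H]1C[C@H](Br)[C@@H](CC)O1 | target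

Total step count: 24. Longest linear sequence: 22 steps (steps 1–3, 5–21, 23 and 24); steps 4 and 22 make the two side reagents.

Steps most likely to fail

Step 9 (acyl radical closure). The acyl radical may be reduced to the aldehyde or lose CO before it cyclises, and the 2,5-cis preference may erode. The fallback closes the same ring with a ketyl radical instead and sets out from acid 11. Chemoselective reduction of the carboxylic acid (BH3·SMe2, THF, 0 °C) should give methyl (2E)-3-{[(2R,3R)-1,2-bis(benzyloxy)-5-hydroxypentan-3-yl]oxy}prop-2-enoate F1. Dess–Martin oxidation then gives methyl (2E)-3-{[(2R,3R)-1,2-bis(benzyloxy)-5-oxopentan-3-yl]oxy}prop-2-enoate F2. SmI2/MeOH in THF at 0 °C should induce reductive 5-exo cyclisation of the aldehyde onto the β-alkoxyacrylate to give the 2,5-cis-2,3-trans hydroxy ester methyl 2-{(2R,3S,5R)-5-[(1R)-1,2-bis(benzyloxy)ethyl]-3-hydroxyoxolan-2-yl}acetate F3. A second Dess–Martin oxidation erases the unwanted C12 configuration and returns to the route at ketone 14.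

Step 18 (double Appel bromination). Substitution at the hindered all-cis C12 position may stall, E2 elimination may compete on heating, and the ring oxygen may participate at C9 and cause retention or ring expansion. The fallback separates activation from displacement and sets out from diol 26. ClCH2SO2Cl with 2,6-lutidine in CH2Cl2 at 0 °C should give (1R)-1-{(2R,4R,5R)-4-[(chloromethanesulfonyl)oxy]-5-ethyloxolan-2-yl}-5-[(4-methoxybenzyl)oxy]pent-3-yn-1-yl chloromethanesulfonate F4. SN2 displacement of both sulfonates with LiBr in THF at rt to 40 °C then returns to the route at dibromide 27.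

Step 23 (cuprate coupling). The epoxy triflate may decompose, the oxirane may be opened in competition, and transfer of the functionalised alkenyl group from copper may be poor. The fallback uses a simple vinyl nucleophile and builds the enyne afterwards; it sets out from epoxy alcohol 30. Triflate 33 is made as before and displaced with the vinyl cuprate from CH2=CHMgBr and CuBr·SMe2 (Et2O, −78 °C) to give (2R,3S,5R)-3-bromo-5-{(1S)-1-bromo-2-[(2R,3S)-3-(prop-2-en-1-yl)oxiran-2-yl]ethyl}-2-ethyloxolane F5. Cross-metathesis with crotonaldehyde (second-generation Hoveyda–Grubbs catalyst, CH2Cl2, 40 °C) should give (2E)-4-{(2S,3R)-3-[(2S)-2-bromo-2-((2R,4S,5R)-4-bromo-5-ethyloxolan-2-yl)ethyl]oxiran-2-yl}but-2-enal F6. Colvin homologation with lithiated Me3SiCHN2 (LDA, THF, −78 to 0 °C) converts the aldehyde into the terminal alkyne and returns to the route at target 37, so that 36 and step 24 are bypassed.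

Further compounds
F1 | step 9 | methyl (2E)-3-{[(2R,3R)-1,2-bis(benzyloxy)-5-hydroxypentan-3-yl]oxy}prop-2-enoate | COC(=O)/C=C/O[C@H](CCO)[C@H](OCc1ccccc1)COCc1ccccc1
F2 | step 9 | methyl (2E)-3-{[(2R,3R)-1,2-bis(benzyloxy)-5-oxopentan-3-yl]oxy}prop-2-enoate | COC(=O)/C=C/O[C@H](CC=O)[C@H](OCc1ccccc1)COCc1ccccc1
F3 | step 9 | methyl 2-{(2R,3S,5R)-5-[(1R)-1,2-bis(benzyloxy)ethyl]-3-hydroxyoxolan-2-yl}acetate | c1ccccc1COC[C@@H](OCc1ccccc1)[C@H]1C[C@H](O)[C@@H](CC(=O)OC)O1
F4 | step 18 | (1R)-1-{(2R,4R,5R)-4-[(chloromethanesulfonyl)oxy]-5-ethyloxolan-2-yl}-5-[(4-methoxybenzyl)oxy]pent-3-yn-1-yl chloromethanesulfonate | COc1ccc(cc1)COCC#CC[C@@H](OS(=O)(=O)CCl)[C@H]1C[C@@H](OS(=O)(=O)CCl)[C@@H](CC)O1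
F5 | step 23 | (2R,3S,5R)-3-bromo-5-{(1S)-1-bromo-2-[(2R,3S)-3-(prop-2-en-1-yl)oxiran-2-yl]ethyl}-2-ethyloxolane | C=CC[C@@H]1O[C@@H]1C[C@H](Br)[C@H]1C[C@H](Br)[C@@H](CC)O1
F6 | step 23 | (2E)-4-{(2S,3R)-3-[(2S)-2-bromo-2-((2R,4S,5R)-4-bromo-5-ethyloxolan-2-yl)ethyl]oxiran-2-yl}but-2-enal | O=C/C=C/C[C@@H]1O[C@@H]1C[C@H](Br)[C@H]1C[C@H](Br)[C@@H](CC)O1
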